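Positions are named by the flavanone numbering of the target throughout, also for open-chain intermediates: O1, C2, C3, C4, C4a, C5–C8, C8a; ring A is the benzo ring, ring C the pyranone, ring B the aryl group on C2.

## Analysis of the target

The target 31 is a flavanonol 3-O-methyl ether, a chroman-4-one. Ring A carries hydroxyls at C5 and C6, a methoxy group at C7 and its only hydrogen at C8; ring C holds O1, C2, C3 and the C4 ketone; ring B is a 3-hydroxy-4-methoxyphenyl group on C2. The two adjacent stereocenters, C2 (R) and C3 (R), place the aryl group and the C3 methoxy group trans on ring C, the diequatorial and thermodynamically preferred arrangement. C3–H is α to the ketone and β to O1, so base can epimerise C3 or open ring C by β-elimination to a chalcone, which erases both centres. The free C5/C6 catechol is easily oxidised, and three methyl ethers (C3, C7, C4′) must stay while three phenols are released. The real difficulty is ring A: four oxygens in three different states and the acyl carbon C4 on C4a, flanked by two of them. On a preformed 3,4,5-trioxygenated phenol the positions that become C4a and C8 are both ortho to the phenol and nearly alike, so acylation and ring closure do not tell the 5,6,7-pattern from the 5,7,8-pattern. The plan rests on dissecting ring A into a four-carbon unit C5–C6–C7–C8 (O, O, OMe, H) and a two-carbon unit C4a–C8a (chain and one oxygen), that is, into a cyclobutenone and a siloxyalkyne. The C2/C3 dyad, an α-methoxy-β-oxy carbonyl motif, is set by an auxiliary-controlled glycolate aldol.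

## Retrosynthetic reasoning

31 from 30. The three phenols (C5, C6, C3′) are unmasked last from tris(benzyl) ether 30. No skeletal bond is cut. The gain is that the catechol and the base-labile ring C only meet a neutral hydrogenolysis, and one operation removes all three groups.

30 from 29. Ring C is opened at O1–C2. C2 is a secondary benzylic carbinol carbon and the C8a hydroxyl an ortho-acyl phenol of suitable acidity, so a Mitsunobu closure fits. Cutting here, and not at C4–C4a or O1–C8a, keeps the aryl ketone intact and needs no aryl halide. The closure inverts C2, so 29 must have C2 (S) and C3 (R), the syn pattern of an aldol. Its C5 oxygen must be blocked so that only the C8a phenol can close.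

29 back to 25 (through 28, 27 and 26). No C–C bond is cut. The C4 ketone is traced back to a silyl-protected carbinol, because a carbonyl conjugated to the alkyne would remove the nucleophilic character the ring synthesis needs. Three silyl ethers of graded lability are used: triethylsilyl on C4–O (off first, to allow oxidation), tert-butyldimethylsilyl on C2–O and triisopropylsilyl on C8a–O (off together, just before ring closure). The C5 benzyl ether of 26 comes from the one free phenol of 25.

25 from 5 and 20. This is the central cut: bonds C4a–C5 and C8–C8a. The two alkyne carbons of 20 become C4a (with the chain) and C8a (with its oxygen); the four ring carbons of 5 become C5, C6, C7 and C8. Every substituent of ring A is then placed by construction, and the C5 oxygen emerges as the only free hydroxyl, which is exactly the handle the later differentiation needs. Forward, the reaction must open the cyclobutenone, join ketene and alkyne with one regiochemistry, and aromatise.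

20 from 14 and 15 (through 17 and 16). The C8a–O bond comes from oxidation of a terminal acetylide to an ynolate and O-silylation. The C4–C4a bond comes from addition of 15 to aldehyde 14. The configuration at C4 is immaterial because C4 ends as the ketone.

14 from 8 and 9 (through 13, 12 and 11), and 8 from 6 and 7. The C2–C3 bond is cut in the aldol sense. A glycolate aldol brings the C3 methoxy group in with the enolate, so no pair of secondary hydroxyls ever has to be told apart. It sets both centres at once in the syn relation that the inverting ring closure requires.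

5 from 1 (through 3 and 4). The cyclobutenone is reached from squarate 1 by two hydride additions. The first, followed by acid, removes one methoxy group; the second creates the C6 carbinol, which is benzylated.

## Alternatives that were turned down

Alternative 1: three-component carbene union. The disconnection cuts C2–C3 and the C3–OMe bond and leaves ring C open. Forward, Rh2(OAc)4 turns the ring A diazoketone A1 into a carbene, the alcohol that supplies the C3 methoxy group forms an oxonium ylide, and a chiral phosphoric acid steers its aldol-type addition to aldehyde 9, giving hydroxy ketone A2.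
- For it: it is clearly stronger in step economy. One step makes two bonds and both stereocenters and delivers C4 as the ketone, where the chosen route spends steps 14 and 15 on the oxidation level.
- Against it: A1 needs a finished ring A with the acyl carbon between two oxygens, so the ring A problem is moved into the synthesis of A1 and not solved. A2 carries three methyl ethers on ring A, so C5 and C6 must later be demethylated beside C7–OMe, C3–OMe and C4′–OMe. That is plausible at C5 (peri to the carbonyl) but unsecured at C6, and the Lewis acids needed threaten ring C.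
- Mechanism: an acyl carbene without a donor substituent gives ylides that collapse by proton shift to the O–H insertion product. Trapping needs a reactive electrophile, and 9 is an electron-rich, sluggish aldehyde. Syn/anti and enantiocontrol next to a di-ortho-substituted aroyl group are not assured.
- In its place the chosen strategy offers a ring A whose oxygens are distinguished from the moment the ring forms, and a dyad set by a dependable auxiliary aldol.

Alternative 2: aryne annulation. The disconnection cuts O1–C8a and C4–C4a and closes ring C in the key step. Forward, fluoride releases an aryne from silyl aryl triflate A3; the alkoxide of hydroxy ester A4 adds at C8a, remote from the C5 alkoxy group, and the C4a aryl anion acylates on the ester to give chromanone A5, which is identical with 30.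
- For it: it is the most convergent plan and stronger on the endgame. A5 is one step from the target, O1–C2 is never broken so no inversion is needed, and the regiochemistry of addition to an alkoxy aryne is well founded.
- Against it: A3 is a benzene with five different substituents and adjacent silyl and triflate groups. Making it demands the very regiocontrolled functionalisation of ring A that is the core problem.
- Mechanism: a secondary alkoxide between an aryl group and an α-methoxy ester carbon is a hindered, weak aryne nucleophile. Under basic fluoride the β-alkoxide of an aldol-type ester can undergo retro-aldol cleavage to 9 and epimerise C3, and the aryl anion may be protonated before it acylates. A4 also needs the anti configuration, which is less directly available than syn.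
- In its place the chosen route builds ring A de novo and exposes the stereocenters to base only under buffered conditions.

Alternative 3: carbonylative flavone assembly. The disconnection cuts C4–C4a, C3–C4 and O1–C2. Forward, PdCl2(PPh3)2 couples iodophenol A6 with alkyne A7 under carbonylative conditions, and the phenol adds to the ynone to close ring C as flavone A8.
- For it: it is the shortest and most robust way to the carbon skeleton, from cheap inputs, and stronger than the chosen route on reliability of the key step itself.
- Against it: A8 is flat. It has no C3 oxygen and no stereocenter, so the C3 methoxy group and both centres would have to be installed on an electron-rich flavone afterwards, for which no dependable enantioselective reduction of the tetrasubstituted C2=C3 bond is at hand. A6 again requires choosing C4a over C8 on a trioxygenated phenol, and C5/C6 must be demethylated selectively at the end.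
- In its place the chosen route carries the stereocenters in from a controlled aldol and never has to dealkylate ring A.

Key step: step 12

Assumption: 3-(benzyloxy)-4-methoxybenzaldehyde 9 is taken as a purchased compound; it is otherwise one benzylation away from isovanillin.
Remark: C4 is carried as a mixture of epimers from 16 to 27. The descriptor of the methoxy-bearing carbon switches between R and S in 16, 17 and 27 only because the CIP ranking of its carbon neighbours changes; its spatial arrangement is never altered.

## Route

Step 1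
Reactants: 1 dimethyl squarate
Product: 3 3-methoxycyclobut-3-ene-1,2-dione, via hydroxycyclobutenone 2 (not isolated)
Conditions: LiAlH(OtBu)3, THF, −78 °C; then 2 M HCl, CH2Cl2, 0 °C
Reagents that add atoms: water, O
Why: The bulky alkoxyaluminium hydride adds once to a squarate carbonyl (1,2-reduction); acid then ionises the carbinol of 2, water adds to the resulting vinylogous oxocarbenium carbon and methanol leaves, which gives the semisquarate (acid-mediated allylic transposition and hydrolysis of a vinylogous ester).

Step 2
Reactants: 3 3-methoxycyclobut-3-ene-1,2-dione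
Product: 4 4-hydroxy-3-methoxycyclobut-2-en-1-one (racemic)
Conditions: LiAlH(OtBu)3, THF, −78 °C; Na2SO4·10H2O quench, filtration; crude product used at once
Reagents that add atoms: none
Why: The carbonyl next to the methoxy-bearing carbon is a plain ketone, while the other is a vinylogous ester deactivated by the methoxy group, so 1,2-hydride addition should occur at the former (chemoselective carbonyl reduction). The new stereocenter is racemic and irrelevant, since this carbon becomes aromatic C6.

Step 3
Reactants: 4 4-hydroxy-3-methoxycyclobut-2-en-1-one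
Product: 5 4-(benzyloxy)-3-methoxycyclobut-2-en-1-one (racemic)
Conditions: BnBr, Ag2O, 4 Å MS, CH2Cl2, rt, dark
Reagents that add atoms: benzyl bromide, BrCc1ccccc1
Why: Ag2O-promoted O-benzylation needs no free alkoxide, which suits the base-labile β-hydroxy enone 4. The ether also removes the hydroxyl that would otherwise trap the ketene on heating.

Step 4
Reactants: 6 (R)-4-benzyloxazolidin-2-one; 7 methoxyacetyl chloride
Product: 8 (R)-4-benzyl-3-(2-methoxyacetyl)oxazolidin-2-one
Conditions: n-BuLi, THF, −78 °C; then 7, −78 → 0 °C
Reagents that add atoms: none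
Why: N-Acylation of the lithiated oxazolidinone with an acid chloride is a standard, clean reaction.

Step 5
Reactants: 8 (R)-4-benzyl-3-(2-methoxyacetyl)oxazolidin-2-one; 9 3-(benzyloxy)-4-methoxybenzaldehyde
Product: 11 (R)-4-benzyl-3-[(2R,3S)-3-[3-(benzyloxy)-4-methoxyphenyl]-3-hydroxy-2-methoxypropanoyl]oxazolidin-2-one, via boron enolate 10 (not isolated)
Conditions: Bu2BOTf, Et3N, CH2Cl2, −78 → 0 °C; 9, −78 → 0 °C; pH 7 buffer, MeOH, 30% H2O2, 0 °C
Reagents that add atoms: none
Why: Evans syn aldol: the (Z)-boron enolate 10 reacts through a closed chair transition state on the face away from the benzyl group of the auxiliary. The (R)-auxiliary should therefore set C3 as R and C2 as S, the syn pair, with the C3 methoxy group already in place.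

Step 6
Reactants: 11 the aldol adduct
Product: 12 (2R,3S)-3-[3-(benzyloxy)-4-methoxyphenyl]-3-hydroxy-N,2-dimethoxy-N-methylpropanamide
Conditions: MeNH(OMe)·HCl, AlMe3, CH2Cl2, −20 → 0 °C; aq. potassium sodium tartrate
Reagents that add atoms: N,O-dimethylhydroxylamine hydrochloride, CNOC.Cl
Why: Aluminium amide transamination of a β-hydroxy imide, assisted by the free hydroxyl, gives the Weinreb amide and returns the auxiliary. No stereocenter is touched.

Step 7
Reactants: 12 the hydroxy Weinreb amide
Product: 13 (2R,3S)-3-[3-(benzyloxy)-4-methoxyphenyl]-3-[(tert-butyldimethylsilyl)oxy]-N,2-dimethoxy-N-methylpropanamide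
Conditions: tBuMe2SiOTf, 2,6-lutidine, CH2Cl2, −78 → 0 °C
Reagents that add atoms: tert-butyldimethylsilyl triflate, CC(C)(C)[Si](C)(C)OS(=O)(=O)C(F)(F)F
Why: Silyl triflate with a hindered base silylates the secondary benzylic hydroxyl; low temperature and excess base prevent ionisation at the electron-rich benzylic carbon.

Step 8
Reactants: 13 the silylated Weinreb amide
Product: 14 (2R,3S)-3-[3-(benzyloxy)-4-methoxyphenyl]-3-[(tert-butyldimethylsilyl)oxy]-2-methoxypropanal
Conditions: iBu2AlH, THF, −78 °C; aq. potassium sodium tartrate; used without storage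
Reagents that add atoms: none
Why: Hydride reduction of a Weinreb amide stops at the aldehyde level because the N-methoxy group holds aluminium in a chelate until work-up. Immediate use avoids epimerisation at C3.

Step 9
Reactants: 14 the aldehyde; 15 ethynylmagnesium bromide
Product: 16 (3RS,4S,5S)-5-[3-(benzyloxy)-4-methoxyphenyl]-5-[(tert-butyldimethylsilyl)oxy]-4-methoxypent-1-yn-3-ol (both epimers at the carbinol carbon)
Conditions: 15, THF, −78 → 0 °C; aq. NH4Cl
Reagents that add atoms: none
Why: 1,2-Addition of an alkynyl Grignard reagent forms the C4–C4a bond. The new carbinol centre is not controlled and need not be, as C4 becomes the ketone.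

Step 10
Reactants: 16 the propargylic alcohol
Product: 17 (3RS,4S,5S)-5-[3-(benzyloxy)-4-methoxyphenyl]-5-[(tert-butyldimethylsilyl)oxy]-4-methoxy-3-[(triethylsilyl)oxy]pent-1-yne
Conditions: Et3SiCl, imidazole, DMAP (cat.), CH2Cl2, 0 °C → rt
Reagents that add atoms: chlorotriethylsilane, CC[Si](Cl)(CC)CC
Why: Standard silylation; the triethylsilyl ether is chosen because it can later be removed before the other two silyl ethers.

Step 11
Reactants: 17 the terminal alkyne
Product: 20 (3RS,4R,5S)-5-[3-(benzyloxy)-4-methoxyphenyl]-5-[(tert-butyldimethylsilyl)oxy]-4-methoxy-3-[(triethylsilyl)oxy]-1-[(triisopropylsilyl)oxy]pent-1-yne, via lithium acetylide 18 (not isolated), via lithium ynolate 19 (not isolated)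
Conditions: LiN(SiMe3)2, THF, −78 °C; LiOOtBu (from tBuOOH and LiN(SiMe3)2), −78 → 0 °C; iPr3SiOTf, −78 → 0 °C; pentane extraction, filtration through Et3N-deactivated silica
Reagents that add atoms: lithium tert-butyl peroxide, CC(C)(C)OO[Li]; triisopropylsilyl triflate, CC(C)[Si](C(C)C)(C(C)C)OS(=O)(=O)C(F)(F)F
Why: Acetylide 18 accepts electrophilic oxygen from the lithium peroxide to give ynolate 19 (known oxidation of lithium acetylides to ynolates). The bulky silyl triflate then silylates oxygen and not carbon, giving the siloxyalkyne.

Step 12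
Reactants: 5 4-(benzyloxy)-3-methoxycyclobut-2-en-1-one; 20 the siloxyalkyne
Product: 25 2-(benzyloxy)-6-[(1RS,2R,3S)-3-[3-(benzyloxy)-4-methoxyphenyl]-3-[(tert-butyldimethylsilyl)oxy]-2-methoxy-1-[(triethylsilyl)oxy]propyl]-3-methoxy-5-[(triisopropylsilyl)oxy]phenol, via vinylketene 21 (not isolated), via vinylcyclobutenone 22 (not isolated), via dienylketene 23 (not isolated), via cyclohexadienone 24 (not isolated)
Conditions: 5 (1.5 equiv, added in portions), degassed toluene, 80 °C, then 110 °C
Reagents that add atoms: none
Why: Heating opens 5 in a conrotatory 4π electrocyclic step, the benzyloxy group turning outward, to vinylketene 21; the ketene C=C adds to 20 in a [2+2] cycloaddition to give 22, which opens again (4π) to dienylketene 23. Ring A is closed by thermal disrotatory 6π electrocyclisation of 23, which forms the C5–C6 bond, and cyclohexadienone 24 tautomerises to phenol 25; the net change is insertion of the two alkyne carbons between C5 and C8, that is, new C4a–C5 and C8–C8a bonds. The closest known reaction type is the Danheiser benzannulation of cyclobutenones with trialkylsiloxyalkynes, which gives resorcinol monosilyl ethers of this substitution pattern. No stereocenter is formed: the centre of racemic 5 is lost on ring opening, C2 and C3 are spectators and C4 stays an epimer mixture. The selectivity needed is the regiochemistry of the [2+2] step, and polarisation secures it: the alkyne carbon β to the siloxy oxygen, which bears the chain, is the nucleophilic terminus and bonds to the electrophilic ketene carbonyl carbon, so the chain ends ortho (C4a) and the siloxy group meta (C8a) to the new C5 hydroxyl. The substituent map follows from connectivity: ketene carbon to C5–OH, C4 of 5 to C6–OBn, C3 to C7–OMe, C2 to C8–H. Both 4π openings are reversible, so the dienylketene geometry able to cyclise is drained by the irreversible 6π closure. Portionwise addition of 5 keeps the concentration of 21 low against dimerisation and against acylation of the product phenol.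

Step 13
Reactants: 25 the ring A phenol
Product: 26 [3,4-bis(benzyloxy)-2-[(1RS,2R,3S)-3-[3-(benzyloxy)-4-methoxyphenyl]-3-[(tert-butyldimethylsilyl)oxy]-2-methoxy-1-[(triethylsilyl)oxy]propyl]-5-methoxyphenoxy]triisopropylsilane
Conditions: BnBr, K2CO3, Bu4NI (cat.), DMF, rt
Reagents that add atoms: benzyl bromide, BrCc1ccccc1
Why: Williamson alkylation of the only free hydroxyl; the carbonate is too weak to disturb the silyl ethers. This benzyl group is what later prevents ring C from closing through the C5 oxygen.

Step 14
Reactants: 26 the fully protected arene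
Product: 27 (1RS,2S,3S)-1-[2,3-bis(benzyloxy)-4-methoxy-6-[(triisopropylsilyl)oxy]phenyl]-3-[3-(benzyloxy)-4-methoxyphenyl]-3-[(tert-butyldimethylsilyl)oxy]-2-methoxypropan-1-ol
Conditions: HF·pyridine, pyridine, THF, 0 °C
Reagents that add atoms: none
Why: Buffered HF·pyridine should cleave the triethylsilyl ether well before the hindered benzylic tert-butyldimethylsilyl ether and the aryl triisopropylsilyl ether (graded silyl lability). The near-neutral medium avoids ionisation at the very electron-rich C4 benzylic carbon.

Step 15
Reactants: 27 the C4 carbinol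
Product: 28 (2R,3S)-1-[2,3-bis(benzyloxy)-4-methoxy-6-[(triisopropylsilyl)oxy]phenyl]-3-[3-(benzyloxy)-4-methoxyphenyl]-3-[(tert-butyldimethylsilyl)oxy]-2-methoxypropan-1-one
Conditions: Dess–Martin periodinane, NaHCO3, CH2Cl2, 0 °C → rt
Reagents that add atoms: none
Why: Dess–Martin oxidation of a secondary benzylic alcohol; both C4 epimers converge on one ketone. The buffered, non-basic medium leaves the α-centre C3 untouched, and no free phenol is present to be oxidised.

Step 16
Reactants: 28 the silylated ketone
Product: 29 (2R,3S)-1-[2,3-bis(benzyloxy)-6-hydroxy-4-methoxyphenyl]-3-[3-(benzyloxy)-4-methoxyphenyl]-3-hydroxy-2-methoxypropan-1-one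
Conditions: Bu4NF, AcOH (1:1), THF, 0 °C → rt
Reagents that add atoms: none
Why: Fluoride cleaves the aryl triisopropylsilyl and the benzylic tert-butyldimethylsilyl ether. Acetic acid keeps phenoxide and alkoxide protonated, so retro-aldol cleavage and β-elimination of the β-hydroxy ketone are held back.

Step 17
Reactants: 29 the hydroxy ketone phenol
Product: 30 (2R,3R)-5,6-bis(benzyloxy)-2-[3-(benzyloxy)-4-methoxyphenyl]-3,7-dimethoxychroman-4-one
Conditions: PPh3, DIAD, THF, 0 °C → rt
Reagents that add atoms: none
Why: Intramolecular Mitsunobu etherification: the C2 hydroxyl is activated on phosphorus and displaced by the C8a phenol in a 6-exo-tet SN2 closure. Inversion turns C2 from S to R while C3 is untouched, which gives the 2,3-trans ring.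

Step 18
Reactants: 30 the tris(benzyl) ether
Product: 31 (2R,3R)-5,6-dihydroxy-2-(3-hydroxy-4-methoxyphenyl)-3,7-dimethoxychroman-4-one
Conditions: H2 (1 atm), 10% Pd/C, EtOAc/MeOH, rt; work-up under argon
Reagents that add atoms: none
Why: Hydrogenolysis of three aryl benzyl ethers over palladium on carbon is neutral, so neither C3 nor ring C is endangered, and the methyl ethers stay.

## Compound list

1 | dimethyl squarate (3,4-dimethoxycyclobut-3-ene-1,2-dione) | COC1=C(OC)C(=O)C1=O | starting material
2 | 4-hydroxy-2,3-dimethoxycyclobut-2-en-1-one (racemic) | COC1=C(OC)C(=O)C1O | intermediate (not isolated)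
3 | 3-methoxycyclobut-3-ene-1,2-dione | COC1=CC(=O)C1=O | intermediate
4 | 4-hydroxy-3-methoxycyclobut-2-en-1-one (racemic) | COC1=CC(=O)C1O | intermediate
5 | 4-(benzyloxy)-3-methoxycyclobut-2-en-1-one (racemic) | COC1=CC(=O)C1OCc1ccccc1 | intermediate
6 | (R)-4-benzyloxazolidin-2-one | O=C1N[C@H](Cc2ccccc2)CO1 | starting material
7 | methoxyacetyl chloride | COCC(=O)Cl | starting material
8 | (R)-4-benzyl-3-(2-methoxyacetyl)oxazolidin-2-one | COCC(=O)N1[C@H](Cc2ccccc2)COC1=O | intermediate
9 | 3-(benzyloxy)-4-methoxybenzaldehyde | COc1ccc(C=O)cc1OCc1ccccc1 | starting material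
10 | (Z)-dibutylboron enolate of 8 | CO/C=C(\OB(CCCC)CCCC)N1[C@H](Cc2ccccc2)COC1=O | intermediate (not isolated)
11 | (R)-4-benzyl-3-[(2R,3S)-3-[3-(benzyloxy)-4-methoxyphenyl]-3-hydroxy-2-methoxypropanoyl]oxazolidin-2-one | COc1ccc([C@H](O)[C@@H](OC)C(=O)N2[C@H](Cc3ccccc3)COC2=O)cc1OCc1ccccc1 | intermediate
12 | (2R,3S)-3-[3-(benzyloxy)-4-methoxyphenyl]-3-hydroxy-N,2-dimethoxy-N-methylpropanamide | COc1ccc([C@H](O)[C@@H](OC)C(=O)N(C)OC)cc1OCc1ccccc1 | intermediate
13 | (2R,3S)-3-[3-(benzyloxy)-4-methoxyphenyl]-3-[(tert-butyldimethylsilyl)oxy]-N,2-dimethoxy-N-methylpropanamide | COc1ccc([C@H](O[Si](C)(C)C(C)(C)C)[C@@H](OC)C(=O)N(C)OC)cc1OCc1ccccc1 | intermediate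
14 | (2R,3S)-3-[3-(benzyloxy)-4-methoxyphenyl]-3-[(tert-butyldimethylsilyl)oxy]-2-methoxypropanal | COc1ccc([C@H](O[Si](C)(C)C(C)(C)C)[C@@H](OC)C=O)cc1OCc1ccccc1 | intermediate
15 | ethynylmagnesium bromide | C#C[Mg]Br | starting material
16 | (3RS,4S,5S)-5-[3-(benzyloxy)-4-methoxyphenyl]-5-[(tert-butyldimethylsilyl)oxy]-4-methoxypent-1-yn-3-ol (epimers at the carbinol carbon) | COc1ccc([C@H](O[Si](C)(C)C(C)(C)C)[C@@H](OC)C(O)C#C)cc1OCc1ccccc1 | intermediate
17 | (3RS,4S,5S)-5-[3-(benzyloxy)-4-methoxyphenyl]-5-[(tert-butyldimethylsilyl)oxy]-4-methoxy-3-[(triethylsilyl)oxy]pent-1-yne | COc1ccc([C@H](O[Si](C)(C)C(C)(C)C)[C@@H](OC)C(O[Si](CC)(CC)CC)C#C)cc1OCc1ccccc1 | intermediate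
18 | lithium acetylide of 17 | COc1ccc([C@H](O[Si](C)(C)C(C)(C)C)[C@@H](OC)C(O[Si](CC)(CC)CC)C#C[Li])cc1OCc1ccccc1 | intermediate (not isolated)
19 | lithium ynolate formed from 18 (same chain, C≡C–OLi) | COc1ccc([C@H](O[Si](C)(C)C(C)(C)C)[C@@H](OC)C(O[Si](CC)(CC)CC)C#CO[Li])cc1OCc1ccccc1 | intermediate (not isolated)
20 | (3RS,4R,5S)-5-[3-(benzyloxy)-4-methoxyphenyl]-5-[(tert-butyldimethylsilyl)oxy]-4-methoxy-3-[(triethylsilyl)oxy]-1-[(triisopropylsilyl)oxy]pent-1-yne | COc1ccc([C@H](O[Si](C)(C)C(C)(C)C)[C@@H](OC)C(O[Si](CC)(CC)CC)C#CO[Si](C(C)C)(C(C)C)C(C)C)cc1OCc1ccccc1 | intermediate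
21 | (3Z)-4-(benzyloxy)-3-methoxybuta-1,3-dien-1-one (vinylketene) | O=C=C/C(OC)=C/OCc1ccccc1 | intermediate (not isolated)
22 | 4-[(Z)-2-(benzyloxy)-1-methoxyethenyl]-3-[(triisopropylsilyl)oxy]cyclobut-2-en-1-one carrying at C2 the silylated chain of 25 ([2+2] adduct) | O=C1C(C(O[Si](CC)(CC)CC)[C@H](OC)[C@@H](O[Si](C)(C)C(C)(C)C)c2ccc(OC)c(OCc3ccccc3)c2)=C(O[Si](C(C)C)(C(C)C)C(C)C)C1/C(OC)=C/OCc1ccccc1 | intermediate (not isolated)
23 | dienylketene from ring opening of 22: 6-(benzyloxy)-5-methoxy-3-[(triisopropylsilyl)oxy]hexa-1,3,5-trien-1-one with the chain of 25 on C2, (3E,5Z) | O=C=C(C(O[Si](CC)(CC)CC)[C@H](OC)[C@@H](O[Si](C)(C)C(C)(C)C)c1ccc(OC)c(OCc2ccccc2)c1)/C(O[Si](C(C)C)(C(C)C)C(C)C)=C\C(OC)=C\OCc1ccccc1 | intermediate (not isolated)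
24 | 6-(benzyloxy)-5-methoxy-3-[(triisopropylsilyl)oxy]cyclohexa-2,4-dien-1-one with the chain of 25 on C2 | O=C1C(C(O[Si](CC)(CC)CC)[C@H](OC)[C@@H](O[Si](C)(C)C(C)(C)C)c2ccc(OC)c(OCc3ccccc3)c2)=C(O[Si](C(C)C)(C(C)C)C(C)C)C=C(OC)C1OCc1ccccc1 | intermediate (not isolated)
25 | 2-(benzyloxy)-6-[(1RS,2R,3S)-3-[3-(benzyloxy)-4-methoxyphenyl]-3-[(tert-butyldimethylsilyl)oxy]-2-methoxy-1-[(triethylsilyl)oxy]propyl]-3-methoxy-5-[(triisopropylsilyl)oxy]phenol | Oc1c(C(O[Si](CC)(CC)CC)[C@H](OC)[C@@H](O[Si](C)(C)C(C)(C)C)c2ccc(OC)c(OCc3ccccc3)c2)c(O[Si](C(C)C)(C(C)C)C(C)C)cc(OC)c1OCc1ccccc1 | intermediate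
26 | [3,4-bis(benzyloxy)-2-[(1RS,2R,3S)-3-[3-(benzyloxy)-4-methoxyphenyl]-3-[(tert-butyldimethylsilyl)oxy]-2-methoxy-1-[(triethylsilyl)oxy]propyl]-5-methoxyphenoxy]triisopropylsilane | C(c1ccccc1)Oc1c(C(O[Si](CC)(CC)CC)[C@H](OC)[C@@H](O[Si](C)(C)C(C)(C)C)c2ccc(OC)c(OCc3ccccc3)c2)c(O[Si](C(C)C)(C(C)C)C(C)C)cc(OC)c1OCc1ccccc1 | intermediate
27 | (1RS,2S,3S)-1-[2,3-bis(benzyloxy)-4-methoxy-6-[(triisopropylsilyl)oxy]phenyl]-3-[3-(benzyloxy)-4-methoxyphenyl]-3-[(tert-butyldimethylsilyl)oxy]-2-methoxypropan-1-ol | C(c1ccccc1)Oc1c(C(O)[C@H](OC)[C@@H](O[Si](C)(C)C(C)(C)C)c2ccc(OC)c(OCc3ccccc3)c2)c(O[Si](C(C)C)(C(C)C)C(C)C)cc(OC)c1OCc1ccccc1 | intermediate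
28 | (2R,3S)-1-[2,3-bis(benzyloxy)-4-methoxy-6-[(triisopropylsilyl)oxy]phenyl]-3-[3-(benzyloxy)-4-methoxyphenyl]-3-[(tert-butyldimethylsilyl)oxy]-2-methoxypropan-1-one | C(c1ccccc1)Oc1c(C(=O)[C@H](OC)[C@@H](O[Si](C)(C)C(C)(C)C)c2ccc(OC)c(OCc3ccccc3)c2)c(O[Si](C(C)C)(C(C)C)C(C)C)cc(OC)c1OCc1ccccc1 | intermediate
29 | (2R,3S)-1-[2,3-bis(benzyloxy)-6-hydroxy-4-methoxyphenyl]-3-[3-(benzyloxy)-4-methoxyphenyl]-3-hydroxy-2-methoxypropan-1-one | C(c1ccccc1)Oc1c(C(=O)[C@H](OC)[C@@H](O)c2ccc(OC)c(OCc3ccccc3)c2)c(O)cc(OC)c1OCc1ccccc1 | intermediate
30 | (2R,3R)-5,6-bis(benzyloxy)-2-[3-(benzyloxy)-4-methoxyphenyl]-3,7-dimethoxychroman-4-one | COc1ccc([C@H]2Oc3cc(OC)c(OCc4ccccc4)c(OCc4ccccc4)c3C(=O)[C@@H]2OC)cc1OCc1ccccc1 | intermediate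
31 | (2R,3R)-5,6-dihydroxy-2-(3-hydroxy-4-methoxyphenyl)-3,7-dimethoxychroman-4-one | COc1ccc([C@H]2Oc3cc(OC)c(O)c(O)c3C(=O)[C@@H]2OC)cc1O | target

## Step count and least certain steps

Total: 18 steps. Longest linear sequence: 15 steps (steps 4–18); the cyclobutenone branch (steps 1–3) joins at step 12.

Step 12 (key step). Vinylketene 21 carries a donor methoxy group and is a weak electrophile, and alkyne 20 has a branched, inductively deactivating substituent on its nucleophilic carbon. Dimerisation of 21, its capture by the phenol of 25 (O-acylation) and thermal rearrangement of 20 to a silylketene may therefore outrun the cycloaddition at the temperature needed to open 5. The fallback changes the way the ketene is made, so that it forms at room temperature in the presence of the alkyne. It sets out from 20 and returns at 25.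
- Purchased methyl 4-(benzyloxy)-3-oxobutanoate F1 is O-methylated with trimethyl orthoformate and catalytic H2SO4 in MeOH to methyl (E)-4-(benzyloxy)-3-methoxybut-2-enoate F2.
- F2 is saponified with LiOH to (E)-4-(benzyloxy)-3-methoxybut-2-enoic acid F3 and converted with oxalyl chloride to (E)-4-(benzyloxy)-3-methoxybut-2-enoyl chloride F4.
- F4 is added slowly to 20 and iPr2NEt in CH2Cl2 at rt. 1,4-Dehydrochlorination should give 21, which is trapped as 22; brief heating in toluene then takes 22 through 23 and 24 to 25.
- This does not help if the alkyne itself is too unreactive.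

Step 11. Oxygen transfer to acetylide 18 may be incomplete (return to 17 on work-up), ynolate 19 may be silylated on carbon, and 20 may hydrolyse during isolation. The fallback reaches the same ynolate by Kowalski homologation of an ester instead of oxidising an acetylide. It sets out from 14 and returns at 20.
- 1-Ethoxyvinyllithium (from ethyl vinyl ether and t-BuLi) adds to 14 to give the 1-ethoxyvinyl carbinol F5, which is silylated (Et3SiCl, imidazole) to its triethylsilyl ether F6.
- Ozonolysis (O3, CH2Cl2/MeOH, −78 °C; Me2S) cleaves the enol ether to the ethyl α-(triethylsilyloxy) ester F7.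
- CH2Br2 and lithium 2,2,6,6-tetramethylpiperidide at −78 °C, then n-BuLi with warming to 0 °C, should rearrange the ester to ynolate 19, which is silylated with iPr3SiOTf as in step 11 to give 20.

Step 17. Enolisation at C3 followed by β-elimination of the activated C2 oxygen would give a chalcone and destroy both stereocenters. Ionisation at the p-methoxybenzylic C2 would leak to the 2,3-cis isomer. The fallback closes ring C before the ketone exists, when C3–H is not acidic. It sets out from 26 and returns at 30.
- Bu4NF/AcOH removes all three silyl groups to give the triol, 1-[2,3-bis(benzyloxy)-6-hydroxy-4-methoxyphenyl]-3-[3-(benzyloxy)-4-methoxyphenyl]-2-methoxypropane-1,3-diol F8.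
- Mitsunobu closure (PPh3, DIAD) should engage the less hindered C2 hydroxyl and not the C4 hydroxyl, which is flanked by two ortho substituents, giving the flavan-4-ol, 5,6-bis(benzyloxy)-2-[3-(benzyloxy)-4-methoxyphenyl]-3,7-dimethoxychroman-4-ol F9.
- Dess–Martin or MnO2 oxidation of F9 gives 30.

Step 14. Discrimination between the three silyl ethers may be poor; early loss of the aryl silyl group would expose a p-alkoxyphenol to the oxidant of step 15. Ionisation at C4, stabilised by ortho and para oxygens of ring A, would lead to substitution or elimination. The fallback avoids the free carbinol altogether. It sets out from 26 and returns at 28, and makes no new compound (F0): DDQ in wet CH2Cl2 should abstract the C4 benzylic hydrogen of the triethylsilyl ether, activated by the electron-rich ring A, and give ketone 28 directly (oxidative conversion of a benzylic silyl ether to the carbonyl compound).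

## Further compounds

F1 | step 12 | methyl 4-(benzyloxy)-3-oxobutanoate (purchased) | COC(=O)CC(=O)COCc1ccccc1
F2 | step 12 | methyl (E)-4-(benzyloxy)-3-methoxybut-2-enoate | COC(=O)/C=C(/OC)COCc1ccccc1
F3 | step 12 | (E)-4-(benzyloxy)-3-methoxybut-2-enoic acid | OC(=O)/C=C(/OC)COCc1ccccc1
F4 | step 12 | (E)-4-(benzyloxy)-3-methoxybut-2-enoyl chloride | ClC(=O)/C=C(/OC)COCc1ccccc1
F5 | step 11 | (4S,5S)-5-[3-(benzyloxy)-4-methoxyphenyl]-5-[(tert-butyldimethylsilyl)oxy]-2-ethoxy-4-methoxypent-1-en-3-ol (epimers at C3) | COc1ccc([C@H](O[Si](C)(C)C(C)(C)C)[C@@H](OC)C(O)C(=C)OCC)cc1OCc1ccccc1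
F6 | step 11 | triethylsilyl ether of F5 | COc1ccc([C@H](O[Si](C)(C)C(C)(C)C)[C@@H](OC)C(O[Si](CC)(CC)CC)C(=C)OCC)cc1OCc1ccccc1
F7 | step 11 | ethyl (3R,4S)-4-[3-(benzyloxy)-4-methoxyphenyl]-4-[(tert-butyldimethylsilyl)oxy]-3-methoxy-2-[(triethylsilyl)oxy]butanoate (epimers at C2) | COc1ccc([C@H](O[Si](C)(C)C(C)(C)C)[C@@H](OC)C(O[Si](CC)(CC)CC)C(=O)OCC)cc1OCc1ccccc1
F0 | step 14 | none | none
F8 | step 17 | (2R,3S)-1-[2,3-bis(benzyloxy)-6-hydroxy-4-methoxyphenyl]-3-[3-(benzyloxy)-4-methoxyphenyl]-2-methoxypropane-1,3-diol (epimers at C1) | C(c1ccccc1)Oc1c(C(O)[C@H](OC)[C@@H](O)c2ccc(OC)c(OCc3ccccc3)c2)c(O)cc(OC)c1OCc1ccccc1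
F9 | step 17 | (2R,3S)-5,6-bis(benzyloxy)-2-[3-(benzyloxy)-4-methoxyphenyl]-3,7-dimethoxychroman-4-ol (epimers at C4) | COc1ccc([C@H]2Oc3cc(OC)c(OCc4ccccc4)c(OCc4ccccc4)c3C(O)[C@@H]2OC)cc1OCc1ccccc1
A1 | alternative 1 | 2-diazo-1-[2,3,4-trimethoxy-6-[(triisopropylsilyl)oxy]phenyl]ethan-1-one | COc1cc(O[Si](C(C)C)(C(C)C)C(C)C)c(C(=O)C=[N+]=[N-])c(OC)c1OC
A2 | alternative 1 | (2R,3S)-3-[3-(benzyloxy)-4-methoxyphenyl]-3-hydroxy-2-methoxy-1-[2,3,4-trimethoxy-6-[(triisopropylsilyl)oxy]phenyl]propan-1-one | COc1ccc([C@H](O)[C@@H](OC)C(=O)c2c(O[Si](C(C)C)(C(C)C)C(C)C)cc(OC)c(OC)c2OC)cc1OCc1ccccc1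
A3 | alternative 2 | 3,4-bis(benzyloxy)-5-methoxy-2-(trimethylsilyl)phenyl trifluoromethanesulfonate | COc1cc(OS(=O)(=O)C(F)(F)F)c([Si](C)(C)C)c(OCc2ccccc2)c1OCc1ccccc1
A4 | alternative 2 | methyl (2R,3R)-3-[3-(benzyloxy)-4-methoxyphenyl]-3-hydroxy-2-methoxypropanoate | COc1ccc([C@@H](O)[C@@H](OC)C(=O)OC)cc1OCc1ccccc1
A5 | alternative 2 | (2R,3R)-5,6-bis(benzyloxy)-2-[3-(benzyloxy)-4-methoxyphenyl]-3,7-dimethoxychroman-4-one | COc1ccc([C@H]2Oc3cc(OC)c(OCc4ccccc4)c(OCc4ccccc4)c3C(=O)[C@@H]2OC)cc1OCc1ccccc1
A6 | alternative 3 | 2-iodo-3,4,5-trimethoxyphenol | COc1cc(O)c(I)c(OC)c1OC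
A7 | alternative 3 | 2-(benzyloxy)-4-ethynyl-1-methoxybenzene | COc1ccc(C#C)cc1OCc1ccccc1
A8 | alternative 3 | 3'-(benzyloxy)-4',5,6,7-tetramethoxyflavone | COc1ccc(-c2cc(=O)c3c(OC)c(OC)c(OC)cc3o2)cc1OCc1ccccc1
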